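4 questions stand on this flask, and I would answer them with one quantity: how much converted material the solution can hold.

    starting material ⇌ isomer of the product A (K1 = 1.3, k1 = 0.0168 s⁻¹)
    starting material ⇌ target (K2 = 1.10, k2 = 0.145 s⁻¹)
    solid substrate ⇌ starting material, rate k3*(cs3 - [starting material]) while solid is left; crystals form when [starting material] > cs3 (cs3 = 18 mM, k3 = 0.0101 s⁻¹)
    crystals ⇌ target, rate k4*(cs4 - [target]) while solid is left; crystals form when [target] > cs4 (cs4 = 0.12 M, k4 = 0.485 s⁻¹)
    starting material ⇌ isomer of the product B (K5 = 1.53, k5 = 0.00630 s⁻¹)

solid substrate 0.50 M; time 1.5 h

1. which holds at 1.5 h: what has brought the reaction to rest, or that it has not come to rest (for what has run out or reacted, a solid counts together with what of it has only dissolved) (forward and back rates have come level / it is still moving / all of the solid substrate has reacted)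
2. part of the solid substrate that has turned into other species by 1.5 h (what has only dissolved does not count)
3. target at 1.5 h, in percent of the solid substrate charged
4. isomer of the product B at 1.5 h, in percent of the solid substrate charged

- amounts and yields of target count crystals too
- given per volume of solution although it is solid: solid substrate, crystals
- at the start none of the solid substrate is in solution
- what has only dissolved of solid substrate counts as not reacted
- the reaction counts as stopped when no species that holds the solid substrate changes by six tenths of a point or more over the second half of the time
- run time (flask): 1.5 h

- Follow one molecule that leaves the solid substrate: in solution it becomes starting material and forks towards target, isomer of the product A or isomer of the product B. Every fork runs back, so at rest you find it in these forms in the ratio of the equilibrium constants (thermodynamic control), with c(starting material) held at 18 mM while solid substrate is left.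
- Multiplying 18 mM by the sum of the 3 equilibrium constants gives 70.7 mM: this is the capacity of the solution, the converted material it holds at rest beside solid.
- By hand, c(target) comes to 19.8 mM, which is less than its solubility of 0.12 M, so you expect no crystals. The dissolved total of 88.7 mM is less than the charge of 0.50 M, so you expect solid substrate to remain.
- Turn the charge first: by hand the capacity stays put while solid is left, so conversion is capacity over charge. That gives 14.1% for this flask, with target at 3.96% and isomer of the product B at 5.51%. For a neighbour flask charged with 0.20 M it gives 35.3%.
- Turn the time next: the solution fills through dissolution, and each entering molecule is shared among the dissolved forms, so I reckon a filling time of 8.14 min. That is shorter than the run of 1.5 h, which holds 11.1 such times, so by hand the flask ends at rest and more time changes little.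
- The forecast gives forward and back rates have come level, conversion 14.14%, target 3.96% and isomer of the product B 5.51%, and holds that “the system has fully reached equilibrium with solid still present”.
- The simulation of this flask gives forward and back rates have come level, conversion 14.1%, target 3.96% and isomer of the product B 5.51%.
- The neighbour flask at 0.20 M gives 35.4% against the reckoned 35.3%, with 65% of its charge still there. The flask at 0.50 M comes to rest with isomer of the product B at 5.51% mainly because that isomer runs back to starting material. With that back run taken away, the answer on rest turns, and isomer of the product B at 1.5 h goes from 5.51% to 72.5%.

The constants used here belong to no real substance; the result is computed.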